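## Structural features

The target is a flavonol. A benzene ring A is fused through C4a and C8a to a 4-pyranone ring C, which carries the 4-hydroxyphenyl ring B on C2, a hydroxyl on C3 and the carbonyl on C4. Ring A has the phloroglucinol pattern, with oxygen on C5, C7 and C8a (the ring oxygen O1), and a 3-methylbut-2-enyl (prenyl) chain on C8, the carbon between O1 and the C7 hydroxyl. The target has no stereocenter, but a saturated precursor of ring C has three contiguous ones at C2, C3 and C4, which only need to be carried, not controlled. The fragile parts are the trisubstituted prenyl alkene, which electrophilic oxidants attack and which strong acid closes onto the neighbouring C7 hydroxyl, and the electron-rich polyphenol. The real difficulty is twofold: the prenyl group must sit on C8 and not on C6, and the 3-hydroxy-4-pyranone must be made without an oxidant that touches the alkene. The key step exploits the fact that C2 (aryl), C3 (oxygen) and C4 (oxygen) of ring C correspond to a three-carbon aryl glycidic aldehyde, while ring A offers two adjacent nucleophilic sites: the phenol oxygen that becomes O1 and the ortho carbon that becomes C4a.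

## Logic of the disconnections

**16 to 15.** The three acetal C–O bonds on O5, O7 and O4′ are cut. One acid-labile group on all three phenols means a single closing operation, and no free phenol meets base, oxidant or magnesium earlier. The gain is a neutral, oxidation-resistant substrate for every preceding step. The demand is that the acid is too mild or too brief to protonate the prenyl alkene next to the freed C7 hydroxyl.

**15 to 13.** No skeletal bond is cut. The C2=C3 double bond and the C4 carbonyl are taken back, through 14, to three sp3 carbons with carbinols at C3 and C4. A saturated ring C can be assembled by polar C–C and C–O bond formation, which the pyranone cannot. The gain is that the three stereocenters need no control. The demand is an oxidant that converts both carbinols to carbonyls without cleaving C3–C4 or touching the alkene, followed by enolization of 14 toward C2.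

**13 to 6 and 10.** The C4–C4a and O1–C2 bonds are cut. Both are polar bonds between a phenol that is nucleophilic at oxygen and at its ortho carbon, and a three-carbon unit that is electrophilic at the formyl carbon and at the benzylic epoxide carbon. This is the largest simplification of the route: ring C disappears and the molecule falls into a ring A piece carrying the prenyl group and a ring B piece. The demand is C-attack at the ortho carbon of 11 (not at the para carbon or through oxygen), then endo opening of the epoxide in 12.

**6 to 5.** The bond between C8 and the prenyl CH2 is cut and exchanged for the O–C bond of an aryl 1,1-dimethylallyl ether. Direct C-prenylation of a phloroglucinol is unselective, whereas a [3,3] shift places exactly one prenyl group on a carbon ortho to the ether oxygen. Because 5 has a mirror plane, its two ortho carbons are equivalent and only one product is possible. The demand is a rearrangement temperature the acetals tolerate.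

**5 to 2 and 4.** The O–C(tertiary) bond is cut. A tertiary allylic ether is not accessible by direct displacement but is accessible through a π-allylpalladium intermediate attacked at its more substituted end. The gain is a symmetric phenol and a carbonate of a commodity alcohol. The demand is branched over linear selectivity and O- over C-allylation.

**2 to 1.** Two acetal O–C bonds are cut. The gain is a commodity triol. The demand is to stop at the bis-ether, which is a statistical problem solved by separation.

**4 to 3.** The O–C(=O) bond is cut. The demand is acylation of a hindered tertiary alcohol, met by forming the alkoxide first.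

**10 to 9.** The two epoxide C–O bonds are cut back to the E alkene of an enal. Putting the epoxide onto the aldehyde oxidation level avoids the 3-(4-alkoxyphenyl)glycidol, whose benzylic C–O bond would ionize under the acid by-products of a peracid epoxidation, and leaves no oxidation to do once the epoxide exists. The gain is one step fewer than a reduce–epoxidize–oxidize sequence and a less labile intermediate. The demand is conjugate addition of peroxide in preference to attack at the formyl carbon.

**9 to 8.** The C=C bond is cut (Wittig retron). The gain is a simple benzaldehyde. The demand is E geometry and a single two-carbon homologation.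

**8 to 7.** The acetal O–C bond is cut. The gain is a commodity phenol aldehyde. The demand is trivial.

## Other disconnections considered

**Alternative 1:** The cut is made in ring A: C8–C8a, C6–C7 and C4a–C8a are broken, so the benzene ring is assembled from 3-ethoxycyclobut-2-en-1-one A1 and triisopropyl[(5-methylhex-4-en-1-yn-1-yl)oxy]silane A2.
- **Forward step:** Heated in toluene, A1 should open to a vinylketene, add across the electron-rich triple bond of A2, open again, close by a 6π electrocyclization and tautomerize to 5-ethoxy-2-(3-methylbut-2-en-1-yl)-3-(triisopropylsilyloxy)phenol A3.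
- **In favour:** Every substituent position follows from the connectivity of the pericyclic cascade. The three oxygens come out chemically distinct, and there is no statistical protection as in step 1. On these two points the alternative is the better of the two.
- **Equal:** Its control over the prenyl position is the equal of the chosen plan, because the symmetry of 5 already allows only one Claisen product.
- **Against:** A3 is only an analogue of 6, so ring C, the actual problem, would still have to be built afterwards, most reasonably by the same step 8. The ring that 1 supplies for nothing is built from A1 and A2, each needing its own multistep preparation. The C5 ethyl ether would have to be cleaved at the end with BCl3 or AlCl3, conditions under which the prenyl group and the C7 hydroxyl are likely to cyclize.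
- **Comparison:** Both plans fix ring A by a thermal pericyclic event. In step economy the chosen plan reaches 6 in four operations from commodity chemicals; the benzannulation would roughly double that and add a dealkylation risk.

**Alternative 2:** The cut is O1–C2 and C3–C4, with nitrogen standing in for the C3 oxygen. The partners would be 2-hydroxy-4,6-bis(methoxymethoxy)-3-(3-methylbut-2-en-1-yl)benzaldehyde A4 (from 6 by magnesium-mediated ortho-formylation) and 1-(methoxymethoxy)-4-[(E)-2-nitroethenyl]benzene A5 (from 8 by a Henry condensation).
- **Forward step:** With DABCO, oxa-Michael addition of the phenoxide, intramolecular Henry reaction of the nitronate with the formyl group and loss of water should give 5,7-bis(methoxymethoxy)-2-[4-(methoxymethoxy)phenyl]-3-nitro-8-(3-methylbut-2-en-1-yl)-2H-chromene A6.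
- **In favour:** The annulation of salicylaldehydes with β-nitrostyrenes is an established reaction class, so the key step rests on firmer precedent than step 8. Neither partner contains an acid-labile epoxide. On both points the alternative is the better. It is the equal of the chosen plan in needing no stereocontrol.
- **Against:** A6 has C3 as C–NO2 and C4 as an sp2 CH. The nitro group must be exchanged for oxygen by a Nef-type operation, whose classical strongly acidic form is incompatible with the acetals and the prenyl group. C4 must then be oxidized separately, all next to an isolated alkene. A5 is a deactivated Michael acceptor because of its para-alkoxy group, and the formyl group of A4 is flanked by two oxygen substituents, so the Henry closure may be slow or reversible.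
- **Comparison:** Both plans close ring C with the ring A phenol oxygen forming O1–C2. The chosen plan delivers C3 and C4 already bearing oxygen, so one oxidation gives the flavonol. The nitro route needs a formylation, the annulation and at least three further functional-group changes of uncertain selectivity, so it would be longer by about two to three steps.

**Alternative 3:** The cut is the single bond C3–C4, made with reversed polarity. The substrate would be the dialdehyde 2-{1-[4-(methoxymethoxy)phenyl]-2-oxoethoxy}-4,6-bis(methoxymethoxy)-3-(3-methylbut-2-en-1-yl)benzaldehyde A7, reached from A4 by O-alkylation with an α-halo arylacetic acid derivative and adjustment of the oxidation level.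
- **Forward step:** A thiazolium-derived carbene with Et3N would add to the ring A formyl group, and the resulting acyl anion equivalent would attack the aliphatic aldehyde, closing ring C as trans-3-hydroxy-5,7-bis(methoxymethoxy)-2-[4-(methoxymethoxy)phenyl]-8-(3-methylbut-2-en-1-yl)chroman-4-one A8.
- **In favour:** A8 is at the dihydroflavonol oxidation level, one dehydrogenation from 15, and never carries the ionizable C4 carbinol of 13. On oxidation level and on the stability of the key-step product the alternative is the better. It is catalytic and metal-free.
- **Against:** The carbene should add faster to the unhindered aliphatic aldehyde than to the electron-rich, doubly ortho-substituted aryl aldehyde. That leads either to the isomeric acyloin or, since that carbon carries an α-aryloxy leaving group, to expulsion of the phenoxide and loss of the O1–C2 bond. A7 is an enolizable α-aryloxy arylacetaldehyde, prone to self-condensation, and needs three to four steps from 6 in which two aldehydes must be told apart.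
- **Comparison:** The chosen key step forms two bonds from two stable-enough fragments in normal polarity; this one forms one bond from a delicate substrate. After the key step both plans need one oxidation step and one deprotection, so they are equal there. Before it the alternative is about three steps longer.

Key step: step 8

Remark on the chemistry: C2, C3 and C4 all become sp2 in step 9, so chiral intermediates are treated as racemates or epimer mixtures with one enantiomer drawn, and the chiral amine catalyst of step 7 may be used as either enantiomer or as the racemate. The structures were checked for consistency and needed no correction: an E alkene gives the trans epoxide, and inversion at its benzylic carbon gives the 2,3-trans diol, so the (2R,3S) epoxide drawn and the (2R,3S) diol drawn belong together.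

## Route

Step 1
Reactants: 1 phloroglucinol (benzene-1,3,5-triol)
Product: 2 3,5-bis(methoxymethoxy)phenol
Conditions: MOMCl (2.0 equiv), i-Pr2NEt (2.2 equiv), DMF, 0 °C to rt; chromatography
Reagents that add atoms: chloromethyl methyl ether (MOMCl), COCCl
Why: O-alkylation of the phenoxide by the chloromethyl ether (acetal formation); two equivalents should give a statistical mixture from which the bis-ether is separated, and the mono-ether can be resubmitted.

Step 2
Reactants: 3 2-methylbut-3-en-2-ol
Product: 4 methyl 2-methylbut-3-en-2-yl carbonate
Conditions: n-BuLi, THF, −78 °C; ClCO2Me, −78 °C to rt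
Reagents that add atoms: methyl chloroformate, COC(=O)Cl
Why: O-acylation of the lithium alkoxide; prior deprotonation is used because the hindered tertiary alcohol is a poor nucleophile toward the chloroformate.

Step 3
Reactants: 2 3,5-bis(methoxymethoxy)phenol; 4 methyl 2-methylbut-3-en-2-yl carbonate
Product: 5 1,3-bis(methoxymethoxy)-5-[(2-methylbut-3-en-2-yl)oxy]benzene
Conditions: Pd(PPh3)4 (2 mol %), THF, 0 °C
Reagents that add atoms: none
Why: Tsuji–Trost O-allylation: zerovalent palladium ionizes the carbonate with loss of CO2, the methoxide set free deprotonates the phenol, and the phenoxide should attack the more substituted end of the 1,1-dimethyl-π-allyl complex under kinetic control at low temperature to give the tertiary aryl ether.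

Step 4
Reactants: 5 1,3-bis(methoxymethoxy)-5-[(2-methylbut-3-en-2-yl)oxy]benzene
Product: 6 3,5-bis(methoxymethoxy)-2-(3-methylbut-2-en-1-yl)phenol
Conditions: DMF, 120 °C, N2
Reagents that add atoms: none
Why: Aromatic Claisen rearrangement: the [3,3] shift bonds the unsubstituted allyl terminus to an ortho carbon and so turns the 1,1-dimethylallyl ether into the C-prenyl phenol; the two ortho carbons are equivalent, so only one regioisomer can form, and tautomerization to the phenol makes the step irreversible.

Step 5
Reactants: 7 4-hydroxybenzaldehyde
Product: 8 4-(methoxymethoxy)benzaldehyde
Conditions: MOMCl, i-Pr2NEt, CH2Cl2, 0 °C to rt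
Reagents that add atoms: chloromethyl methyl ether (MOMCl), COCCl
Why: Standard acetal protection of a phenol; the same group as on ring A allows one global deprotection at the end.

Step 6
Reactants: 8 4-(methoxymethoxy)benzaldehyde
Product: 9 (E)-3-[4-(methoxymethoxy)phenyl]prop-2-enal
Conditions: Ph3P=CHCHO (1.1 equiv), PhMe, 90 °C
Reagents that add atoms: (triphenylphosphoranylidene)acetaldehyde, O=CC=P(c1ccccc1)(c1ccccc1)c1ccccc1
Why: Wittig olefination with a stabilized formyl ylide, which should be E-selective; only a slight excess of ylide is used so that the product enal is not homologated a second time.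

Step 7
Reactants: 9 (E)-3-[4-(methoxymethoxy)phenyl]prop-2-enal
Product: 10 trans-3-[4-(methoxymethoxy)phenyl]oxirane-2-carbaldehyde (drawn as 2R,3S; enantiomeric composition immaterial)
Conditions: 35% aq. H2O2 (1.3 equiv), 2-{bis[3,5-bis(trifluoromethyl)phenyl](trimethylsilyloxy)methyl}pyrrolidine (10 mol %), CH2Cl2, rt; used at once after drying
Reagents that add atoms: hydrogen peroxide, OO
Why: Amine-catalysed nucleophilic epoxidation of an enal: hydrogen peroxide adds in conjugate fashion to the iminium ion and the resulting enamine closes the ring by displacing hydroxide from the peroxide oxygen, so the E alkene gives the trans epoxide (C2 and C3 set relative to each other by the alkene geometry); the conditions are non-acidic, which spares the ionizable para-alkoxyphenyl epoxide.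

Step 8
Reactants: 6 3,5-bis(methoxymethoxy)-2-(3-methylbut-2-en-1-yl)phenol; 10 trans-3-[4-(methoxymethoxy)phenyl]oxirane-2-carbaldehyde
Product: 13 2,3-trans-5,7-bis(methoxymethoxy)-2-[4-(methoxymethoxy)phenyl]-8-(3-methylbut-2-en-1-yl)chroman-3,4-diol (racemic; both C4 epimers), via bromomagnesium phenoxide 11 (not isolated), via epoxy carbinol adduct 12 (not isolated)
Conditions: EtMgBr (1.0 equiv), Et2O, 0 °C; evaporate, PhMe; 10 (1.1 equiv), −20 °C to rt; pH 7 phosphate buffer
Reagents that add atoms: none
Why: Proposed new method: deprotonation of 6 by EtMgBr gives the phenoxide 11, whose magnesium binds the formyl oxygen of 10 and delivers the aldehyde carbon through a six-membered chelate to the only free ortho carbon (the future C4a), after which tautomerization gives the magnesium-bound epoxy carbinol 12; the closest known reaction types are the ortho-selective hydroxyalkylation of magnesium phenoxides with aldehydes in non-coordinating solvents and the endo opening of aryl epoxides by phenols used to close flavan-3-ols, and the novelty lies in running the two as one cascade on an epoxy aldehyde. Ring C then closes by a 6-endo opening of the epoxide: the phenol oxygen of 12 attacks the benzylic carbon (the future C2), which is activated by magnesium on the epoxide oxygen and by the para-alkoxyphenyl group, in preference to 5-exo attack at the non-benzylic carbon. The attack goes with inversion at C2 while C3 keeps the configuration it had in the epoxide, so the trans epoxide leads to the 2,3-trans relationship; C4 is new and is expected as a mixture of epimers because the chelate need not favour one face of the aldehyde strongly. None of this matters for the target, since C2, C3 and C4 all become sp2 in step 9. The selectivity the step needs is ortho-C over para-C and over O-attack, secured by chelation at the single free hydroxyl (the para carbon between the two acetals cannot be reached through the chelate), and endo over exo opening, secured by the cation-stabilizing ring B. Toluene instead of an ether solvent keeps magnesium free to bind the aldehyde, one equivalent of Grignard reagent prevents ethyl addition to 10, and a neutral quench with immediate use protects the ionizable C4 carbinol of 13.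

Step 9
Reactants: 13 2,3-trans-5,7-bis(methoxymethoxy)-2-[4-(methoxymethoxy)phenyl]-8-(3-methylbut-2-en-1-yl)chroman-3,4-diol (crude)
Product: 15 3-hydroxy-5,7-bis(methoxymethoxy)-2-[4-(methoxymethoxy)phenyl]-8-(3-methylbut-2-en-1-yl)-4H-chromen-4-one, via chroman-3,4-dione 14 (not isolated)
Conditions: (COCl)2 (5 equiv), DMSO (10 equiv), CH2Cl2, −78 °C; Et3N (15 equiv), −78 to 0 °C
Reagents that add atoms: none
Why: Swern oxidation turns both secondary carbinols into carbonyls without C–C cleavage; the 1,2-dione 14 has an acidic, doubly activated C2–H and should enolize under Et3N to the 3-hydroxy-4-pyranone, which removes all three stereocenters, and the isolated prenyl alkene and the acetals are inert to activated DMSO.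

Step 10
Reactants: 15 3-hydroxy-5,7-bis(methoxymethoxy)-2-[4-(methoxymethoxy)phenyl]-8-(3-methylbut-2-en-1-yl)-4H-chromen-4-one
Product: 16 8-prenylkaempferol, 3,5,7-trihydroxy-2-(4-hydroxyphenyl)-8-(3-methylbut-2-en-1-yl)-4H-chromen-4-one
Conditions: 3 M aq. HCl, MeOH, 50 °C, monitored and stopped at full conversion
Reagents that add atoms: none
Why: Acid-catalysed transacetalization of the three methoxymethyl ethers to methanol (loss as dimethoxymethane); moderate temperature and short exposure are chosen so that the acetals cleave faster than the prenyl alkene is protonated, and the flavonol core is acid-stable.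

## Compound list

1 | phloroglucinol (benzene-1,3,5-triol) | Oc1cc(O)cc(O)c1 | starting material
2 | 3,5-bis(methoxymethoxy)phenol | COCOc1cc(O)cc(OCOC)c1 | intermediate
3 | 2-methylbut-3-en-2-ol | C=CC(C)(C)O | starting material
4 | methyl 2-methylbut-3-en-2-yl carbonate | C=CC(C)(C)OC(=O)OC | intermediate
5 | 1,3-bis(methoxymethoxy)-5-[(2-methylbut-3-en-2-yl)oxy]benzene | C=CC(C)(C)Oc1cc(OCOC)cc(OCOC)c1 | intermediate
6 | 3,5-bis(methoxymethoxy)-2-(3-methylbut-2-en-1-yl)phenol | CC(C)=CCc1c(O)cc(OCOC)cc1OCOC | intermediate
7 | 4-hydroxybenzaldehyde | O=Cc1ccc(O)cc1 | starting material
8 | 4-(methoxymethoxy)benzaldehyde | COCOc1ccc(C=O)cc1 | intermediate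
9 | (E)-3-[4-(methoxymethoxy)phenyl]prop-2-enal | O=C/C=C/c1ccc(OCOC)cc1 | intermediate
10 | trans-3-[4-(methoxymethoxy)phenyl]oxirane-2-carbaldehyde (drawn as 2R,3S) | O=C[C@@H]1O[C@H]1c1ccc(OCOC)cc1 | intermediate
11 | bromomagnesium 3,5-bis(methoxymethoxy)-2-(3-methylbut-2-en-1-yl)phenoxide (formed in the flask, not isolated) | CC(C)=CCc1c(O[Mg]Br)cc(OCOC)cc1OCOC | intermediate
12 | 2-{hydroxy[trans-3-(4-(methoxymethoxy)phenyl)oxiran-2-yl]methyl}-3,5-bis(methoxymethoxy)-6-(3-methylbut-2-en-1-yl)phenol, present as its magnesium chelate (not isolated; carbinol carbon both epimers) | CC(C)=CCc1c(O)c(C(O)[C@@H]2O[C@H]2c2ccc(OCOC)cc2)c(OCOC)cc1OCOC | intermediate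
13 | 2,3-trans-5,7-bis(methoxymethoxy)-2-[4-(methoxymethoxy)phenyl]-8-(3-methylbut-2-en-1-yl)chroman-3,4-diol (racemic, drawn as 2R,3S; both C4 epimers) | CC(C)=CCc1c(OCOC)cc(OCOC)c2c1O[C@H](c1ccc(OCOC)cc1)[C@@H](O)C2O | intermediate
14 | 5,7-bis(methoxymethoxy)-2-[4-(methoxymethoxy)phenyl]-8-(3-methylbut-2-en-1-yl)chroman-3,4-dione (racemic, one enantiomer drawn; not isolated) | CC(C)=CCc1c(OCOC)cc(OCOC)c2c1O[C@H](c1ccc(OCOC)cc1)C(=O)C2=O | intermediate
15 | 3-hydroxy-5,7-bis(methoxymethoxy)-2-[4-(methoxymethoxy)phenyl]-8-(3-methylbut-2-en-1-yl)-4H-chromen-4-one | CC(C)=CCc1c(OCOC)cc(OCOC)c2c(=O)c(O)c(-c3ccc(OCOC)cc3)oc12 | intermediate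
16 | 8-prenylkaempferol, 3,5,7-trihydroxy-2-(4-hydroxyphenyl)-8-(3-methylbut-2-en-1-yl)-4H-chromen-4-one (no stereocenter) | CC(C)=CCc1c(O)cc(O)c2c(=O)c(O)c(-c3ccc(O)cc3)oc12 | target

## Step count and least certain steps

Total: 10 steps. Longest linear sequence: 6 steps (1, 3, 4, 8, 9, 10 from phloroglucinol; equally 5, 6, 7, 8, 9, 10 from 4-hydroxybenzaldehyde).

**Step 8 (key step, proposed new method).**
- Most likely failure: ionization of the magnesium-bound C4 carbinol, which is flanked by three donor oxygens, to an ortho-quinone methide that is captured by a second phenoxide. Also possible is Lewis-acid-induced rearrangement or bromide opening of the electron-rich aryl epoxide before the C–C bond forms. Both would drain material before ring closure.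
- Fallback (known chemistry), from 6 and 9, returning at 13:
  - 6 and 9 are condensed with catalytic ethylenediammonium diacetate in toluene at 110 °C. Ortho-hydroxyalkylation, loss of water to an ortho-quinone methide and oxa-6π electrocyclization should give 5,7-bis(methoxymethoxy)-2-[4-(methoxymethoxy)phenyl]-8-(3-methylbut-2-en-1-yl)-2H-chromene F1.
  - The conjugated cis alkene C3=C4 of F1 is epoxidized in preference to the isolated prenyl alkene by a Jacobsen–Katsuki epoxidation: racemic [N,N′-bis(3,5-di-tert-butylsalicylidene)cyclohexane-1,2-diaminato]manganese chloride, buffered NaOCl, CH2Cl2, 0 °C. Attack anti to the C2 aryl group should give 2,3-trans-3,4-epoxy-5,7-bis(methoxymethoxy)-2-[4-(methoxymethoxy)phenyl]-8-(3-methylbut-2-en-1-yl)chroman F2.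
  - F2 is opened by water at the activated C4 in aqueous THF at pH 7 to give 13.

**Step 7.**
- Most likely failure: slow conjugate addition of peroxide to the iminium ion, which the para-alkoxy group deactivates, so that oxidation at the formyl carbon competes; and loss of the labile aryl epoxide by ring opening during isolation.
- Fallback, from 8, returning at 10: Darzens condensation of 8 with methyl chloroacetate and NaOMe in MeOH at 0 °C should give methyl trans-3-[4-(methoxymethoxy)phenyl]oxirane-2-carboxylate F3. The ester group stabilizes this epoxide. Half-reduction with i-Bu2AlH in CH2Cl2 at −78 °C then gives 10.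

**Step 9.**
- Most likely failure: ionization of the activated C4 alkoxysulfonium intermediate (substitution by chloride or elimination) instead of ylide fragmentation, and an incomplete second oxidation.
- Fallback, from 13, returning at 15: the benzylic C4 carbinol alone is oxidized with MnO2 in CH2Cl2 at rt to trans-3-hydroxy-5,7-bis(methoxymethoxy)-2-[4-(methoxymethoxy)phenyl]-8-(3-methylbut-2-en-1-yl)chroman-4-one F4 (the same compound as A8). The remaining α-ketol is then oxidized with Dess–Martin periodinane and NaHCO3 in CH2Cl2; the dione formed should enolize to 15.

**Step 10.**
- Most likely failure: acid-catalysed addition of the freed C7 hydroxyl to the protonated prenyl alkene, closing a dimethyldihydropyran ring, or addition of HCl or methanol across the alkene.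
- Fallback, from 15, returning at 16: the Brønsted acid is replaced by a buffered acetal-to-silyl-ether exchange. TMSOTf and 2,2′-bipyridyl in MeCN at 0 °C should give 8-(3-methylbut-2-en-1-yl)-3,5,7-tris(trimethylsilyloxy)-2-[4-(trimethylsilyloxy)phenyl]-4H-chromen-4-one F5. Neutral hydrolysis of the silyl ethers with water at rt then gives 16.

**Step 3.**
- Most likely failure: attack of the phenoxide at the unsubstituted allyl terminus, or re-ionization of the tertiary ether and isomerization to the linear prenyl ether, which would not give 6 on heating; C-allylation of the electron-rich ring is a further possibility.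
- Fallback, from 2, returning at 5: alkylation of 2 with 3-chloro-3-methylbut-1-yne (CuCl2 catalyst, DBU, MeCN, 0 °C) should give 1,3-bis(methoxymethoxy)-5-[(2-methylbut-3-yn-2-yl)oxy]benzene F6, in which the ether position is fixed. Semihydrogenation (H2, Pd/CaCO3 poisoned with Pb(OAc)2, quinoline, EtOAc) then gives 5.

## Further compounds

F1 | step 8 | 5,7-bis(methoxymethoxy)-2-[4-(methoxymethoxy)phenyl]-8-(3-methylbut-2-en-1-yl)-2H-chromene (racemic, one enantiomer drawn) | CC(C)=CCc1c(OCOC)cc(OCOC)c2c1O[C@H](c1ccc(OCOC)cc1)C=C2
F2 | step 8 | 2,3-trans-3,4-epoxy-5,7-bis(methoxymethoxy)-2-[4-(methoxymethoxy)phenyl]-8-(3-methylbut-2-en-1-yl)chroman (racemic, one enantiomer drawn) | CC(C)=CCc1c(OCOC)cc(OCOC)c2c1O[C@H](c1ccc(OCOC)cc1)[C@H]3O[C@@H]23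
F3 | step 7 | methyl trans-3-[4-(methoxymethoxy)phenyl]oxirane-2-carboxylate (racemic, one enantiomer drawn) | COC(=O)[C@@H]1O[C@H]1c1ccc(OCOC)cc1
F4 | step 9 | trans-3-hydroxy-5,7-bis(methoxymethoxy)-2-[4-(methoxymethoxy)phenyl]-8-(3-methylbut-2-en-1-yl)chroman-4-one (racemic, one enantiomer drawn) | CC(C)=CCc1c(OCOC)cc(OCOC)c2c1O[C@H](c1ccc(OCOC)cc1)[C@@H](O)C2=O
F5 | step 10 | 8-(3-methylbut-2-en-1-yl)-3,5,7-tris(trimethylsilyloxy)-2-[4-(trimethylsilyloxy)phenyl]-4H-chromen-4-one | CC(C)=CCc1c(O[Si](C)(C)C)cc(O[Si](C)(C)C)c2c(=O)c(O[Si](C)(C)C)c(-c3ccc(O[Si](C)(C)C)cc3)oc12
F6 | step 3 | 1,3-bis(methoxymethoxy)-5-[(2-methylbut-3-yn-2-yl)oxy]benzene | C#CC(C)(C)Oc1cc(OCOC)cc(OCOC)c1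
A1 | alternative 1 | 3-ethoxycyclobut-2-en-1-one | CCOC1=CC(=O)C1
A2 | alternative 1 | triisopropyl[(5-methylhex-4-en-1-yn-1-yl)oxy]silane | CC(C)=CCC#CO[Si](C(C)C)(C(C)C)C(C)C
A3 | alternative 1 | 5-ethoxy-2-(3-methylbut-2-en-1-yl)-3-(triisopropylsilyloxy)phenol | CCOc1cc(O)c(CC=C(C)C)c(O[Si](C(C)C)(C(C)C)C(C)C)c1
A4 | alternative 2 | 2-hydroxy-4,6-bis(methoxymethoxy)-3-(3-methylbut-2-en-1-yl)benzaldehyde | CC(C)=CCc1c(O)c(C=O)c(OCOC)cc1OCOC
A5 | alternative 2 | 1-(methoxymethoxy)-4-[(E)-2-nitroethenyl]benzene | COCOc1ccc(/C=C/[N+](=O)[O-])cc1
A6 | alternative 2 | 5,7-bis(methoxymethoxy)-2-[4-(methoxymethoxy)phenyl]-3-nitro-8-(3-methylbut-2-en-1-yl)-2H-chromene (racemic, one enantiomer drawn) | CC(C)=CCc1c(OCOC)cc(OCOC)c2C=C([N+](=O)[O-])[C@H](c3ccc(OCOC)cc3)Oc12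
A7 | alternative 3 | 2-{1-[4-(methoxymethoxy)phenyl]-2-oxoethoxy}-4,6-bis(methoxymethoxy)-3-(3-methylbut-2-en-1-yl)benzaldehyde (racemic, one enantiomer drawn) | CC(C)=CCc1c(O[C@@H](C=O)c2ccc(OCOC)cc2)c(C=O)c(OCOC)cc1OCOC
A8 | alternative 3 | trans-3-hydroxy-5,7-bis(methoxymethoxy)-2-[4-(methoxymethoxy)phenyl]-8-(3-methylbut-2-en-1-yl)chroman-4-one (racemic, one enantiomer drawn) | O=C1c2c(OCOC)cc(OCOC)c(CC=C(C)C)c2O[C@H](c2ccc(OCOC)cc2)[C@H]1O
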